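## Structural features

The target is a lignan ester built on a tetrahydrofuran (ring O1–C2–C3–C4–C5). C2 carries a 4‑hydroxy‑3,5‑dimethoxyphenyl (syringyl) ring, C3 an acyloxymethyl arm, C4 a 4‑hydroxy‑3‑methoxybenzyl (guaiacylmethyl) group, and C5 is an unsubstituted OCH2. The C3 oxygen is esterified with (E)‑ferulic acid. C2, C3 and C4 are three contiguous stereocentres, (2S,3R,4R). The aryl group and the CH2O arm are trans, while the CH2O arm and the benzyl group are cis, so the ring holds the less stable 3,4‑cis relation next to a 2,3‑trans one. The fragile parts are the three free phenols, the cinnamate (reducible, base‑labile) and above all the C2–O1 bond. That bond is a benzylic ether para to an oxygen donor: it ionises under acid (epimerisation at C2, or capture of the cation by the guaiacyl ring to an aryltetralin) and can be hydrogenolysed. The real difficulty is to fix C3 absolutely and to place C2 trans and C4 cis to it, without exposing the finished ring to strong acid and without carrying the cinnamate through a reduction. The key step uses the same property that makes C2 fragile. Because the syringyl ring stabilises positive charge on C2, the O1–C2 bond can be made last from an enolate oxygen, and C2, C3 and C4 can be stored as a cyclopropane whose formyl group on C4 supplies C5 and O1. Only C3 then has to be carried as a stereocentre; C2 is re‑set by C3 during ring closure, and C4 is left trigonal (C4=C5) for a face‑selective hydrogenation.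

## Logic of the disconnections

22 ⇒ 21 ⇒ 17 + 20. The acyl C–O bond of the cinnamate is cut, and the three phenolic O–H bonds are replaced by O–Si bonds (21). The conjugated ester is the group least compatible with hydride reagents, Lewis acids and hydrogenation, so it enters last. The problem shrinks to alcohol 17, which holds all three stereocentres, and acid 20. The forward demand is that the primary hydroxyl of 17 is the only free one, and that all three phenols carry the same fluoride‑labile silyl group so that one mild step frees them beside the ester and the benzylic ether.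

17 ⇒ 16 ⇒ 15. The primary O–H is traced back to an O–SiEt3 bond (16), and the C4–H and C5–H bonds are removed to give the C4=C5 enol ether 15. C4, with its cis relation to C3, is the contra‑thermodynamic centre; making it trigonal postpones it to a step that is biased by the neighbouring C3 arm. One stereocentre disappears and an enol ether appears, which is the natural product of a ring closure through oxygen. The forward step must add hydrogen anti to the C3 arm without cleaving C2–O1, and the C3 silyl ether must be removable beside two aryl silyl ethers.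

15 ⇒ 14 (key step). The O1–C2 bond is cut and C2 is joined to C4, so the dihydrofuran becomes cyclopropane 14 with C5/O1 as a formyl group. C2 is the one position that supports a cation, so the forward reaction is an easy heterolysis and recombination, and a cyclopropane is reachable by carbene addition to an alkene. The heterocycle is exchanged for a carbocycle with an established enantioselective assembly, and the configuration of C2 in 14 no longer matters. The forward step must break only the C2–C4 bond, close through oxygen, give the 2,3‑trans product, and leave the enol ether and the silyl ethers intact.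

14 ⇒ 13 ⇒ 12 ⇒ 11. The formyl C–H is exchanged for a C–N bond (13), the O–Si bond for O–H (12), and the amide C–N bond is cut with reconnection of the C3 oxygen to the carbonyl carbon (lactone 11). The cis relation of formyl and CH2O in 14 points to a ring. Both oxygen functions and their relative configuration then come from one lactone. The forward demands are an opening that does not ionise the donor–acceptor cyclopropane, silylation before the hydroxy amide can relactonise, and a reduction that stops at the aldehyde.

11 ⇒ 10. The two cyclopropane bonds from the quaternary carbon (to the aryl‑bearing and to the CH2O‑bearing carbon) are cut, leaving a carbene (stored as a diazo ester) and an E‑alkene in one molecule. Intramolecular carbene addition makes the three‑membered ring and the lactone together and transfers the alkene geometry. All stereochemistry reduces to one facial choice by a chiral catalyst, and 10 has no stereocentre. The catalyst must control that face and suppress the 1,2‑hydride shift open to an α‑alkyl carbenoid.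

10 ⇒ 8 ⇒ 4 + 7. The C=N2 bond is removed (diazo transfer to the α‑carbon of 8), and the ester C–O bond is cut. The ester joins two C6–C3 units at their natural polarity, and two achiral phenylpropanoids remain. The α‑CH2 of a plain ester is not acidic enough for direct diazo transfer and must be activated in passing; the esterification must not ionise the electron‑rich allylic alcohol.

4 ⇒ 3 ⇒ 2 ⇒ 1; 7 ⇒ 5; 20 ⇒ 18. No skeletal bond is cut: only O–Si, ester C–O and C–H bonds change. This brings all three fragments back to commercial hydroxy acids. The forward demand is that the phenol, not the acid, ends up silylated.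

## Other disconnections considered

Alternative 1: The cut is C2–C3 and C4–C5, dividing the ring into the three‑atom unit C2–O1–C5 and the two‑atom unit C3–C4. In the forward step fluoride (CsF) removes the silyl group of the α‑chloro ether A1 with loss of chloride. The resulting carbonyl ylide adds across the double bond of the chiral butenolide A2, on the face away from the menthyloxy group, to give the cis‑fused bicyclic lactone A3.
- In favour: one operation makes two C–C bonds, the ring and all three stereocentres. The cis ring fusion of A3 guarantees the 3,4‑cis relation; on this point the alternative is better than the chosen plan, where C4 depends on a separate hydrogenation. It needs no diazo compound and no precious metal, which is also better.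
- Against: A1 is an α‑chloro ether at a tri‑oxygenated benzylic carbon and should ionise or hydrolyse very readily. The 2,3‑trans relation rests only on the exo/endo preference of the cycloaddition. A2 belongs to the antipode of the commonly used auxiliary series. Both arms of A3 are at the wrong oxidation level: the acetal carbon must be unmasked, arylated and deoxygenated to become the guaiacylmethyl group, in a molecule that already holds the labile C2–O1 bond. The lactone carbonyl must be reduced, and the benzyl ether exchanged before the cinnamate enters.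
- Comparison: on structure A3 maps C2, C3 and C4 correctly and beats the chosen plan at C4, but lacks the guaiacyl ring. On mechanism a concerted cycloaddition replaces a stepwise ionisation, and both are sound. On step economy the tail after A3 (an estimated seven or more operations) makes it no shorter and probably longer.

Alternative 2: The cut is O1–C2 and C3–C4. In the forward step zerovalent palladium with a chiral diphosphine opens racemic A5 to an alkoxide/π‑allylpalladium zwitterion. The alkoxide adds to the benzylidene carbon of A4, and the malonate carbanion closes on the internal allyl terminus to give A6.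
- In favour: the step is convergent, catalytic and enantioselective from an achiral acceptor and a racemic epoxide, both enantiomers of A5 passing through one π‑allyl intermediate. In convergence and in the cost of the chiral information it is better than the chosen plan.
- Against: A4 is a weak Michael acceptor because of its tri‑oxygenated aryl group, and the oxa‑Michael addition is reversible. C3 of A6 is a quaternary malonate carbon, so the C3 stereocentre still has to be created by removing one ester; it must end trans to the aryl group but cis to the C4 arm, for which there is no clear bias. The vinyl group holds one carbon too many, so it must be cleaved, arylated and deoxygenated. The benzyl ether again needs exchanging.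
- Comparison: on structure A6 delivers C2 and C4 but neither C3 nor the guaiacyl ring. On mechanism both plans close the ring from a zwitterion, here by reversible alkoxide addition and in the chosen plan by collapse of an ion pair. On step economy it is clearly worse (an estimated eight or more steps after A6).

Alternative 3: The cut is C3–C4 only. In the forward step trivalent titanium (Cp2TiCl, from Cp2TiCl2 and Zn) opens the oxirane of ether A7 homolytically to the C3 radical, with a titanium alkoxide on the CH2O arm. A 5‑exo‑trig addition to the cinnamyl double bond forms C3–C4, and the benzylic radical is reduced by a second equivalent and protonated. The product A8 is the same compound as 17.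
- In favour: the whole skeleton appears in one step with the correct oxidation levels and protecting groups, and the route would meet the chosen one at 17 after roughly half as many steps. In step economy it is clearly better. The neutral radical conditions are at least the equal of the chosen plan in tolerance of the benzylic ether and the silyl ethers.
- Against: C3 and C4 are both set in one radical transition state, controlled by C2 alone. The 2,3‑trans relation should be dependable, but the 3,4‑cis versus trans preference is expected to be moderate. Enantiopurity has to be built into A7, whose carbinol carbon would come from a kinetic‑resolution epoxidation (half of the material at best). That carbon must then be etherified as a hindered, ionisable benzylic alkoxide. Titanium is used stoichiometrically.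
- Comparison: on structure the two are equal (A8 = 17). On mechanism one radical event stands against three separately tunable polar events (catalyst for C3, ring closure for C2, hydrogenation for C4). The chosen plan is preferred for the reliability of each stereochemical event, not for brevity.

Key step: step 11

Abbreviations: TBS = tert‑butyldimethylsilyl, TES = triethylsilyl; TBSO and TESO are the corresponding silyloxy groups.

The enantiomer of the catalyst that attacks the alkene face leading to the (1S,5R,6S) lactone 11 is used in step 7.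

Remark on the structures and the design of the precursor:
- In 14 and 15 the CH2O‑bearing carbon has the same spatial arrangement as C3 of 22, and 15 has C2 as in 22, so no structure needed correcting.
- The silyl pattern of 14 (aryl TBS, alkyl TES) is kept on purpose: the primary ether must later leave under acid weak enough for the aryl silyl ethers and the benzylic ether.
- Three points are strengthened: transient trifluoroacetyl activation for the diazo transfer (step 6), a lactone opening free of Lewis acid (step 8), and a buffered, water‑free key step.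

## Route

Step 1
Reactants: 1 sinapic acid
Product: 2 methyl (E)-3-(4-hydroxy-3,5-dimethoxyphenyl)prop-2-enoate
Conditions: MeOH, H2SO4 (cat.), reflux
Reagents that add atoms: methanol, CO
Why: Fischer esterification driven by methanol as solvent; the phenol and the E‑alkene are not affected.

Step 2
Reactants: 2 methyl (E)-3-(4-hydroxy-3,5-dimethoxyphenyl)prop-2-enoate
Product: 3 methyl (E)-3-[4-(TBSO)-3,5-dimethoxyphenyl]prop-2-enoate
Conditions: TBSCl, imidazole, DMF, rt
Reagents that add atoms: tert-butyldimethylsilyl chloride, CC(C)(C)[Si](C)(C)Cl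
Why: Imidazole‑mediated O‑silylation of the phenol; the two flanking methoxy groups slow the reaction but make the aryl silyl ether robust toward the bases and hydrides used later.

Step 3
Reactants: 3 methyl (E)-3-[4-(TBSO)-3,5-dimethoxyphenyl]prop-2-enoate
Product: 4 (E)-3-[4-(TBSO)-3,5-dimethoxyphenyl]prop-2-en-1-ol
Conditions: i-Bu2AlH, CH2Cl2, −78 °C to 0 °C; aq. potassium sodium tartrate
Reagents that add atoms: none
Why: 1,2‑Reduction of the α,β‑unsaturated ester by the aluminium hydride gives the allylic alcohol with the E geometry retained; the aryl silyl ether is inert.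

Step 4
Reactants: 5 3-(4-hydroxy-3-methoxyphenyl)propanoic acid
Product: 7 3-[4-(TBSO)-3-methoxyphenyl]propanoic acid, via bis-silyl propanoate 6 (not isolated)
Conditions: TBSCl (2.2 equiv), imidazole, DMF, rt; then AcOH/THF/H2O, rt
Reagents that add atoms: tert-butyldimethylsilyl chloride, CC(C)(C)[Si](C)(C)Cl
Why: Exhaustive silylation followed by selective hydrolysis of the far more labile silyl ester; dilute acetic acid leaves the aryl silyl ether in place.

Step 5
Reactants: 4 (E)-3-[4-(TBSO)-3,5-dimethoxyphenyl]prop-2-en-1-ol; 7 3-[4-(TBSO)-3-methoxyphenyl]propanoic acid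
Product: 8 (E)-3-[4-(TBSO)-3,5-dimethoxyphenyl]prop-2-en-1-yl 3-[4-(TBSO)-3-methoxyphenyl]propanoate
Conditions: EDC·HCl, DMAP, CH2Cl2, 0 °C to rt
Reagents that add atoms: none
Why: Steglich esterification; the neutral carbodiimide/DMAP conditions avoid ionisation of the electron‑rich cinnamyl alcohol, which an acid chloride or acid catalysis would risk.

Step 6
Reactants: 8 (E)-3-[4-(TBSO)-3,5-dimethoxyphenyl]prop-2-en-1-yl 3-[4-(TBSO)-3-methoxyphenyl]propanoate
Product: 10 (E)-3-[4-(TBSO)-3,5-dimethoxyphenyl]prop-2-en-1-yl 2-diazo-3-[4-(TBSO)-3-methoxyphenyl]propanoate, via 2-trifluoroacetyl ester 9 (not isolated)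
Conditions: LiN(SiMe3)2, THF, −78 °C; CF3CO2CH2CF3, −78 °C; aq. NH4Cl; then 4-AcNHC6H4SO2N3, Et3N, H2O (1 equiv), MeCN, rt
Reagents that add atoms: 4-acetamidobenzenesulfonyl azide, CC(=O)Nc1ccc(cc1)S(=O)(=O)N=[N+]=[N-] (supplies the N2 unit of 10); 2,2,2-trifluoroethyl trifluoroacetate, O=C(OCC(F)(F)F)C(F)(F)F (supplies the CF3CO group of intermediate 9 only)
Why: Detrifluoroacetylative (Regitz‑type deacylative) diazo transfer: the lithium enolate is C‑trifluoroacetylated, and the resulting 1,3‑dicarbonyl compound takes the diazo group from the sulfonyl azide and passes the trifluoroacetyl group to the sulfonamide. The enolate is kept at −78 °C so that the allylic ester does not undergo Ireland–Claisen rearrangement.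

Step 7
Reactants: 10 (E)-3-[4-(TBSO)-3,5-dimethoxyphenyl]prop-2-en-1-yl 2-diazo-3-[4-(TBSO)-3-methoxyphenyl]propanoate
Product: 11 (1S,5R,6S)-1-[4-(TBSO)-3-methoxybenzyl]-6-[4-(TBSO)-3,5-dimethoxyphenyl]-3-oxabicyclo[3.1.0]hexan-2-one
Conditions: Rh2(PTTL)4 (dirhodium tetrakis[N-phthaloyl-tert-leucinate], 1 mol %, enantiomer chosen for the (1S,5R,6S) product), CH2Cl2, −78 °C, slow addition of 10, then to −40 °C
Reagents that add atoms: none
Why: Intramolecular cyclopropanation of an allylic diazo ester through a rhodium carbenoid. The E geometry is transferred stereospecifically (aryl exo, trans to CH2O), the tether enforces the cis relation of carbonyl and CH2O, and the chiral carboxylate ligands select the alkene face, which fixes C5 of 11 (C3 of the target) and with it C1 and C6. Bulky phthalimido carboxylate ligands and low temperature are the established means of disfavouring the 1,2‑hydride shift of α‑alkyl carbenoids.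

Step 8
Reactants: 11 (1S,5R,6S)-1-[4-(TBSO)-3-methoxybenzyl]-6-[4-(TBSO)-3,5-dimethoxyphenyl]-3-oxabicyclo[3.1.0]hexan-2-one
Product: 12 (1S,2S,3R)-3-(hydroxymethyl)-N-methoxy-N-methyl-1-[4-(TBSO)-3-methoxybenzyl]-2-[4-(TBSO)-3,5-dimethoxyphenyl]cyclopropane-1-carboxamide
Conditions: MeNH(OMe)·HCl, i-PrMgCl, THF, −20 °C to 0 °C; aq. NH4Cl
Reagents that add atoms: N,O-dimethylhydroxylamine hydrochloride, CNOC.Cl
Why: Aminolysis of the lactone by the chloromagnesium amide gives the N‑methoxy‑N‑methylamide (Weinreb amide) and frees the primary alcohol; no stereocentre is touched. The basic magnesium reagent is preferred to an aluminium amide because a Lewis acid could ionise this donor–acceptor cyclopropane at the syringyl carbon.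

Step 9
Reactants: 12 (1S,2S,3R)-3-(hydroxymethyl)-N-methoxy-N-methyl-1-[4-(TBSO)-3-methoxybenzyl]-2-[4-(TBSO)-3,5-dimethoxyphenyl]cyclopropane-1-carboxamide
Product: 13 (1S,2S,3R)-N-methoxy-N-methyl-1-[4-(TBSO)-3-methoxybenzyl]-2-[4-(TBSO)-3,5-dimethoxyphenyl]-3-[(TESO)methyl]cyclopropane-1-carboxamide
Conditions: Et3SiCl, imidazole, CH2Cl2, 0 °C (crude 12 used at once)
Reagents that add atoms: chlorotriethylsilane, CC[Si](CC)(CC)Cl
Why: Prompt O‑silylation blocks relactonisation of the cis hydroxy amide; the TES group is chosen because it can later be removed by weak acid beside the aryl TBS ethers.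

Step 10
Reactants: 13 (1S,2S,3R)-N-methoxy-N-methyl-1-[4-(TBSO)-3-methoxybenzyl]-2-[4-(TBSO)-3,5-dimethoxyphenyl]-3-[(TESO)methyl]cyclopropane-1-carboxamide
Product: 14 (1S,2S,3R)-1-[4-(TBSO)-3-methoxybenzyl]-2-[4-(TBSO)-3,5-dimethoxyphenyl]-3-[(TESO)methyl]cyclopropane-1-carbaldehyde
Conditions: i-Bu2AlH, THF, −78 °C; aq. potassium sodium tartrate
Reagents that add atoms: none
Why: Hydride reduction of the Weinreb amide stops at the chelated tetrahedral intermediate, which gives the aldehyde on work‑up. The α‑carbon is quaternary, so it cannot epimerise. Should 14 begin to rearrange on silica, the crude aldehyde is taken directly into step 11.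

Step 11
Reactants: 14 (1S,2S,3R)-1-[4-(TBSO)-3-methoxybenzyl]-2-[4-(TBSO)-3,5-dimethoxyphenyl]-3-[(TESO)methyl]cyclopropane-1-carbaldehyde
Product: 15 (2S,3R)-2-[4-(TBSO)-3,5-dimethoxyphenyl]-4-[4-(TBSO)-3-methoxybenzyl]-3-[(TESO)methyl]-2,3-dihydrofuran
Conditions: Sc(OTf)3 (10 mol %), 2,6-di-tert-butyl-4-methylpyridine (20 mol %), 4 Å molecular sieves, CH2Cl2, −20 °C to 0 °C; then Et3N
Reagents that add atoms: none
Why: Sc(OTf)3 binds the formyl oxygen, and the cyclopropane bond between the syringyl‑bearing carbon and the formyl‑bearing carbon (C2–C4 in product numbering), the only bond flanked by a donor and an acceptor, ionises to a benzylic cation paired with a scandium enolate. The enolate oxygen then adds to the cation (O1–C2); this is the Lewis acid‑promoted Cloke–Wilson rearrangement of a donor–acceptor cyclopropyl carbonyl compound to a 2,3‑dihydrofuran, the closest known reaction type. The one ring formed is the five‑membered O1–C2–C3–C4–C5 ring, closed in the 5‑(enolendo)‑exo‑trig mode through oxygen, whose in‑plane lone pair can reach the cation although the enol double bond ends inside the ring; return through the enolate carbon only regenerates the strained cyclopropane. C2 is the single new stereocentre: it passes through a planar cation, so its configuration in 14 is irrelevant, and it is set by the untouched C3 centre, the aryl group taking the face anti to the CH2OTES arm both kinetically and, because the O1–C2 bond can re‑ionise, thermodynamically. C3 lies on no bond that breaks and keeps the configuration fixed in step 7. Three selectivities are needed: cleavage of C2–C4 and not C3–C4, secured by the 4‑silyloxy‑3,5‑dimethoxyphenyl donor on C2 while C3 bears only CH2OTES; closure through oxygen and not through the guaiacyl ring, secured by ion pairing, low temperature and an amine quench as soon as 14 is consumed; and survival of the enol ether and the TES ether, secured by the sieves and the hindered pyridine, which remove water and adventitious TfOH.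

Step 12
Reactants: 15 (2S,3R)-2-[4-(TBSO)-3,5-dimethoxyphenyl]-4-[4-(TBSO)-3-methoxybenzyl]-3-[(TESO)methyl]-2,3-dihydrofuran
Product: 16 (2S,3R,4R)-2-[4-(TBSO)-3,5-dimethoxyphenyl]-4-[4-(TBSO)-3-methoxybenzyl]-3-[(TESO)methyl]tetrahydrofuran
Conditions: H2 (1 atm), 5% Pd/C, Et3N (trace), EtOAc, rt
Reagents that add atoms: none
Why: Heterogeneous syn‑hydrogenation of the trisubstituted enol ether. The CH2OTES arm on the adjacent C3 shields one face, so both hydrogens should arrive anti to it, placing the guaiacylmethyl group cis to that arm and creating the 4R centre. The trace of amine keeps the medium non‑acidic and tempers the catalyst against hydrogenolysis of the benzylic C2–O1 bond.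

Step 13
Reactants: 16 (2S,3R,4R)-2-[4-(TBSO)-3,5-dimethoxyphenyl]-4-[4-(TBSO)-3-methoxybenzyl]-3-[(TESO)methyl]tetrahydrofuran
Product: 17 {(2S,3R,4R)-2-[4-(TBSO)-3,5-dimethoxyphenyl]-4-[4-(TBSO)-3-methoxybenzyl]tetrahydrofuran-3-yl}methanol
Conditions: PPTS (cat.), MeOH/CH2Cl2, 0 °C
Reagents that add atoms: none
Why: Acid‑catalysed methanolysis removes the primary TES ether, which is far more acid‑labile than the aryl TBS ethers; pyridinium tosylate at 0 °C is too weak to ionise the benzylic C2–O1 bond.

Step 14
Reactants: 18 ferulic acid
Product: 20 (E)-3-[4-(TBSO)-3-methoxyphenyl]prop-2-enoic acid, via bis-silyl ferulate 19 (not isolated)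
Conditions: TBSCl (2.2 equiv), imidazole, DMF, rt; then AcOH/THF/H2O, rt
Reagents that add atoms: tert-butyldimethylsilyl chloride, CC(C)(C)[Si](C)(C)Cl
Why: Same silylation and selective silyl ester hydrolysis as in step 4; the phenol is masked so that the acid cannot self‑acylate in the coupling.

Step 15
Reactants: 17 {(2S,3R,4R)-2-[4-(TBSO)-3,5-dimethoxyphenyl]-4-[4-(TBSO)-3-methoxybenzyl]tetrahydrofuran-3-yl}methanol; 20 (E)-3-[4-(TBSO)-3-methoxyphenyl]prop-2-enoic acid
Product: 21 {(2S,3R,4R)-2-[4-(TBSO)-3,5-dimethoxyphenyl]-4-[4-(TBSO)-3-methoxybenzyl]tetrahydrofuran-3-yl}methyl (E)-3-[4-(TBSO)-3-methoxyphenyl]prop-2-enoate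
Conditions: EDC·HCl, DMAP, CH2Cl2, 0 °C to rt
Reagents that add atoms: none
Why: Steglich esterification of the only free hydroxyl; the neutral conditions leave the benzylic ether and the E‑alkene of the acid unchanged.

Step 16
Reactants: 21 {(2S,3R,4R)-2-[4-(TBSO)-3,5-dimethoxyphenyl]-4-[4-(TBSO)-3-methoxybenzyl]tetrahydrofuran-3-yl}methyl (E)-3-[4-(TBSO)-3-methoxyphenyl]prop-2-enoate
Product: 22 {(2S,3R,4R)-2-(4-hydroxy-3,5-dimethoxyphenyl)-4-(4-hydroxy-3-methoxybenzyl)tetrahydrofuran-3-yl}methyl (E)-3-(4-hydroxy-3-methoxyphenyl)prop-2-enoate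
Conditions: Bu4NF, AcOH, THF, 0 °C
Reagents that add atoms: none
Why: Fluoride cleaves the three aryl silyl ethers in one operation, the phenoxides being good leaving groups from silicon. Acetic acid buffers the phenoxides so that the cinnamate ester and the benzylic ether are not exposed to strong base.

## Compound list

1 | sinapic acid, (E)-3-(4-hydroxy-3,5-dimethoxyphenyl)prop-2-enoic acid | COc1cc(/C=C/C(=O)O)cc(OC)c1O | starting material
2 | methyl (E)-3-(4-hydroxy-3,5-dimethoxyphenyl)prop-2-enoate | COC(=O)/C=C/c1cc(OC)c(O)c(OC)c1 | intermediate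
3 | methyl (E)-3-[4-(TBSO)-3,5-dimethoxyphenyl]prop-2-enoate | COC(=O)/C=C/c1cc(OC)c(O[Si](C)(C)C(C)(C)C)c(OC)c1 | intermediate
4 | (E)-3-[4-(TBSO)-3,5-dimethoxyphenyl]prop-2-en-1-ol | OC/C=C/c1cc(OC)c(O[Si](C)(C)C(C)(C)C)c(OC)c1 | intermediate
5 | 3-(4-hydroxy-3-methoxyphenyl)propanoic acid | COc1cc(CCC(=O)O)ccc1O | starting material
6 | TBS 3-[4-(TBSO)-3-methoxyphenyl]propanoate (not isolated) | COc1cc(CCC(=O)O[Si](C)(C)C(C)(C)C)ccc1O[Si](C)(C)C(C)(C)C | intermediate
7 | 3-[4-(TBSO)-3-methoxyphenyl]propanoic acid | COc1cc(CCC(=O)O)ccc1O[Si](C)(C)C(C)(C)C | intermediate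
8 | (E)-3-[4-(TBSO)-3,5-dimethoxyphenyl]prop-2-en-1-yl 3-[4-(TBSO)-3-methoxyphenyl]propanoate | COc1cc(CCC(=O)OC/C=C/c2cc(OC)c(O[Si](C)(C)C(C)(C)C)c(OC)c2)ccc1O[Si](C)(C)C(C)(C)C | intermediate
9 | (E)-3-[4-(TBSO)-3,5-dimethoxyphenyl]prop-2-en-1-yl 4,4,4-trifluoro-2-[4-(TBSO)-3-methoxybenzyl]-3-oxobutanoate (not isolated; α-carbon not configured) | COc1cc(CC(C(=O)C(F)(F)F)C(=O)OC/C=C/c2cc(OC)c(O[Si](C)(C)C(C)(C)C)c(OC)c2)ccc1O[Si](C)(C)C(C)(C)C | intermediate
10 | (E)-3-[4-(TBSO)-3,5-dimethoxyphenyl]prop-2-en-1-yl 2-diazo-3-[4-(TBSO)-3-methoxyphenyl]propanoate | COc1cc(CC(=[N+]=[N-])C(=O)OC/C=C/c2cc(OC)c(O[Si](C)(C)C(C)(C)C)c(OC)c2)ccc1O[Si](C)(C)C(C)(C)C | intermediate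
11 | (1S,5R,6S)-1-[4-(TBSO)-3-methoxybenzyl]-6-[4-(TBSO)-3,5-dimethoxyphenyl]-3-oxabicyclo[3.1.0]hexan-2-one | O1C[C@@H]2[C@@H](c3cc(OC)c(O[Si](C)(C)C(C)(C)C)c(OC)c3)[C@@]2(C1=O)Cc1ccc(O[Si](C)(C)C(C)(C)C)c(OC)c1 | intermediate
12 | (1S,2S,3R)-3-(hydroxymethyl)-N-methoxy-N-methyl-1-[4-(TBSO)-3-methoxybenzyl]-2-[4-(TBSO)-3,5-dimethoxyphenyl]cyclopropane-1-carboxamide | OC[C@@H]1[C@@H](c2cc(OC)c(O[Si](C)(C)C(C)(C)C)c(OC)c2)[C@@]1(C(=O)N(C)OC)Cc1ccc(O[Si](C)(C)C(C)(C)C)c(OC)c1 | intermediate
13 | (1S,2S,3R)-N-methoxy-N-methyl-1-[4-(TBSO)-3-methoxybenzyl]-2-[4-(TBSO)-3,5-dimethoxyphenyl]-3-[(TESO)methyl]cyclopropane-1-carboxamide | CC[Si](CC)(CC)OC[C@@H]1[C@@H](c2cc(OC)c(O[Si](C)(C)C(C)(C)C)c(OC)c2)[C@@]1(C(=O)N(C)OC)Cc1ccc(O[Si](C)(C)C(C)(C)C)c(OC)c1 | intermediate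
14 | (1S,2S,3R)-1-[4-(TBSO)-3-methoxybenzyl]-2-[4-(TBSO)-3,5-dimethoxyphenyl]-3-[(TESO)methyl]cyclopropane-1-carbaldehyde | CC[Si](CC)(CC)OC[C@@H]1[C@@H](c2cc(OC)c(O[Si](C)(C)C(C)(C)C)c(OC)c2)[C@@]1(C=O)Cc1ccc(O[Si](C)(C)C(C)(C)C)c(OC)c1 | intermediate
15 | (2S,3R)-2-[4-(TBSO)-3,5-dimethoxyphenyl]-4-[4-(TBSO)-3-methoxybenzyl]-3-[(TESO)methyl]-2,3-dihydrofuran | CC[Si](CC)(CC)OC[C@H]1C(Cc2ccc(O[Si](C)(C)C(C)(C)C)c(OC)c2)=CO[C@@H]1c1cc(OC)c(O[Si](C)(C)C(C)(C)C)c(OC)c1 | intermediate
16 | (2S,3R,4R)-2-[4-(TBSO)-3,5-dimethoxyphenyl]-4-[4-(TBSO)-3-methoxybenzyl]-3-[(TESO)methyl]tetrahydrofuran | CC[Si](CC)(CC)OC[C@H]1[C@@H](Cc2ccc(O[Si](C)(C)C(C)(C)C)c(OC)c2)CO[C@@H]1c1cc(OC)c(O[Si](C)(C)C(C)(C)C)c(OC)c1 | intermediate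
17 | {(2S,3R,4R)-2-[4-(TBSO)-3,5-dimethoxyphenyl]-4-[4-(TBSO)-3-methoxybenzyl]tetrahydrofuran-3-yl}methanol | OC[C@H]1[C@@H](Cc2ccc(O[Si](C)(C)C(C)(C)C)c(OC)c2)CO[C@@H]1c1cc(OC)c(O[Si](C)(C)C(C)(C)C)c(OC)c1 | intermediate
18 | ferulic acid, (E)-3-(4-hydroxy-3-methoxyphenyl)prop-2-enoic acid | COc1cc(/C=C/C(=O)O)ccc1O | starting material
19 | TBS (E)-3-[4-(TBSO)-3-methoxyphenyl]prop-2-enoate (not isolated) | COc1cc(/C=C/C(=O)O[Si](C)(C)C(C)(C)C)ccc1O[Si](C)(C)C(C)(C)C | intermediate
20 | (E)-3-[4-(TBSO)-3-methoxyphenyl]prop-2-enoic acid | COc1cc(/C=C/C(=O)O)ccc1O[Si](C)(C)C(C)(C)C | intermediate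
21 | {(2S,3R,4R)-2-[4-(TBSO)-3,5-dimethoxyphenyl]-4-[4-(TBSO)-3-methoxybenzyl]tetrahydrofuran-3-yl}methyl (E)-3-[4-(TBSO)-3-methoxyphenyl]prop-2-enoate | COc1cc(/C=C/C(=O)OC[C@H]2[C@@H](Cc3ccc(O[Si](C)(C)C(C)(C)C)c(OC)c3)CO[C@@H]2c2cc(OC)c(O[Si](C)(C)C(C)(C)C)c(OC)c2)ccc1O[Si](C)(C)C(C)(C)C | intermediate
22 | {(2S,3R,4R)-2-(4-hydroxy-3,5-dimethoxyphenyl)-4-(4-hydroxy-3-methoxybenzyl)tetrahydrofuran-3-yl}methyl (E)-3-(4-hydroxy-3-methoxyphenyl)prop-2-enoate (CNP0289934.1) | COc1cc(/C=C/C(=O)OC[C@H]2[C@@H](Cc3ccc(O)c(OC)c3)CO[C@@H]2c2cc(OC)c(O)c(OC)c2)ccc1O | target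

## Step count and least certain steps

Total: 16 steps. Longest linear sequence: 14 steps (steps 1–3, 5–13, 15 and 16, from 1). Steps 4 and 14 prepare the two side components.

Step 11 (key step). What may go wrong: during re‑ionisation of the O1–C2 bond the benzylic cation may be captured irreversibly by the electron‑rich guaiacyl ring (Friedel–Crafts closure to a six‑membered carbocycle). Alternatively, acid may remove the TES group, after which the freed hydroxyl forms a hemiacetal with the formyl group and blocks the rearrangement. Fallback, setting out from 11 and returning at 17: the O1–C2 bond is made by the classical closure of a hydroxyl on a benzylic cation instead of by enolate capture.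
- Lactone 11, itself a donor–acceptor cyclopropane, is opened at the syringyl carbon by methanol under Sc(OTf)3 catalysis, and the α‑centre is then equilibrated with DBU. This should give the trans‑disubstituted (3R,4R)-3-[4-(TBSO)-3-methoxybenzyl]-4-{[4-(TBSO)-3,5-dimethoxyphenyl](methoxy)methyl}dihydrofuran-2(3H)-one F1, either epimer at the methoxy carbon being usable.
- LiBH4 in THF reduces F1 to (2R,3R)-2-{[4-(TBSO)-3,5-dimethoxyphenyl](methoxy)methyl}-3-[4-(TBSO)-3-methoxybenzyl]butane-1,4-diol F2.
- Catalytic camphorsulfonic acid in CH2Cl2 at 0 °C ionises the benzylic methyl ether of F2, and the hydroxyl four carbons away closes the tetrahydrofuran trans to the C3 arm, giving 17. The other hydroxyl would have to form a four‑membered ring.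
- A trans butyrolactone of this kind corresponds to the 3,4‑cis tetrahydrofuran, so C4 is set by equilibration and steps 8–13 are bypassed.

Step 7. What may go wrong: 1,2‑hydride migration from the benzylic CH2 within the rhodium carbenoid may outrun cyclopropanation, or facial discrimination of the alkene may be insufficient. Fallback, setting out from 10 and returning at 11: asymmetric catalysis is given up for resolution. Compound 10 is decomposed with the achiral, very bulky Rh2(O2CCPh3)4 (dirhodium tetrakis(triphenylacetate)), the carboxylate type best suited to suppress the hydride shift. The racemic lactone is separated by preparative chromatography on a chiral stationary phase. Compound 11 goes on, and its mirror image, (1R,5S,6R)-1-[4-(TBSO)-3-methoxybenzyl]-6-[4-(TBSO)-3,5-dimethoxyphenyl]-3-oxabicyclo[3.1.0]hexan-2-one F3, is set aside.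

Step 12. What may go wrong: facial selectivity may be poor, because the C2 aryl group on the opposite face competes with the C3 arm for control of adsorption; the benzylic C2–O1 bond may also be hydrogenolysed on palladium. Fallback, setting out from 15 and returning at 16: substrate control on a metal surface is replaced by reagent control in solution. Compound 15 is hydrogenated with a cationic iridium phosphine–oxazoline complex, [Ir(cod)(L)]B(ArF)4 with L = tBu‑PHOX, in CH2Cl2 buffered with a hindered base. The ligand enantiomer is chosen so that it reinforces delivery anti to the CH2OTES arm. This catalyst class is established for trisubstituted enol ethers and does not cleave benzylic ethers. No new compound is involved. If both modes fail, the detour through F1 and F2 described for step 11 bypasses the hydrogenation altogether.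

Step 8. What may go wrong: aminolysis at the hindered carbonyl on the quaternary cyclopropane carbon may be slow, and the hydroxy amide may relactonise during work‑up. Fallback, setting out from 11 and returning at 14: the two oxygen functions are differentiated by sterics instead of through an amide.
- LiBH4 reduces 11 to the diol (1S,2S,3R)-1,3-bis(hydroxymethyl)-1-[4-(TBSO)-3-methoxybenzyl]-2-[4-(TBSO)-3,5-dimethoxyphenyl]cyclopropane F4.
- Et3SiCl (1 equiv) with imidazole at −78 °C silylates the less hindered hydroxymethyl group on the CH carbon, to give {(1S,2S,3R)-1-[4-(TBSO)-3-methoxybenzyl]-2-[4-(TBSO)-3,5-dimethoxyphenyl]-3-[(TESO)methyl]cyclopropyl}methanol F5.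
- Dess–Martin periodinane buffered with NaHCO3 oxidises the remaining neopentyl alcohol to 14.

## Further compounds

F1 | step 11 | (3R,4R)-3-[4-(TBSO)-3-methoxybenzyl]-4-{[4-(TBSO)-3,5-dimethoxyphenyl](methoxy)methyl}dihydrofuran-2(3H)-one (methoxy carbon: either epimer) | O=C1OC[C@H](C(OC)c2cc(OC)c(O[Si](C)(C)C(C)(C)C)c(OC)c2)[C@H]1Cc1ccc(O[Si](C)(C)C(C)(C)C)c(OC)c1
F2 | step 11 | (2R,3R)-2-{[4-(TBSO)-3,5-dimethoxyphenyl](methoxy)methyl}-3-[4-(TBSO)-3-methoxybenzyl]butane-1,4-diol (methoxy carbon: either epimer) | OC[C@H](C(OC)c1cc(OC)c(O[Si](C)(C)C(C)(C)C)c(OC)c1)[C@H](CO)Cc1ccc(O[Si](C)(C)C(C)(C)C)c(OC)c1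
F3 | step 7 | (1R,5S,6R)-1-[4-(TBSO)-3-methoxybenzyl]-6-[4-(TBSO)-3,5-dimethoxyphenyl]-3-oxabicyclo[3.1.0]hexan-2-one (enantiomer of 11) | O1C[C@H]2[C@H](c3cc(OC)c(O[Si](C)(C)C(C)(C)C)c(OC)c3)[C@]2(C1=O)Cc1ccc(O[Si](C)(C)C(C)(C)C)c(OC)c1
F0 | step 12 | none | none
F4 | step 8 | (1S,2S,3R)-1,3-bis(hydroxymethyl)-1-[4-(TBSO)-3-methoxybenzyl]-2-[4-(TBSO)-3,5-dimethoxyphenyl]cyclopropane (numbered as 14) | OC[C@@H]1[C@@H](c2cc(OC)c(O[Si](C)(C)C(C)(C)C)c(OC)c2)[C@@]1(CO)Cc1ccc(O[Si](C)(C)C(C)(C)C)c(OC)c1
F5 | step 8 | {(1S,2S,3R)-1-[4-(TBSO)-3-methoxybenzyl]-2-[4-(TBSO)-3,5-dimethoxyphenyl]-3-[(TESO)methyl]cyclopropyl}methanol | CC[Si](CC)(CC)OC[C@@H]1[C@@H](c2cc(OC)c(O[Si](C)(C)C(C)(C)C)c(OC)c2)[C@@]1(CO)Cc1ccc(O[Si](C)(C)C(C)(C)C)c(OC)c1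
A1 | alternative 1 | chloro[4-(benzyloxy)-3,5-dimethoxyphenyl]methyl (trimethylsilyl)methyl ether (racemic) | COc1cc(C(Cl)OC[Si](C)(C)C)cc(OC)c1OCc1ccccc1
A2 | alternative 1 | (5S)-5-[(1S,2R,5S)-2-isopropyl-5-methylcyclohexyloxy]furan-2(5H)-one | C[C@H]1CC[C@@H]([C@H](C1)O[C@H]2OC(=O)C=C2)C(C)C
A3 | alternative 1 | exo-2-[4-(benzyloxy)-3,5-dimethoxyphenyl]-6-[(1S,2R,5S)-menthyloxy]-3,7-dioxabicyclo[3.3.0]octan-8-one | C[C@H]1CC[C@@H]([C@H](C1)O[C@H]2OC(=O)[C@H]3[C@@H]2CO[C@@H]3c4cc(OC)c(OCc5ccccc5)c(OC)c4)C(C)C
A4 | alternative 2 | dimethyl 2-[4-(benzyloxy)-3,5-dimethoxybenzylidene]malonate | COC(=O)C(=Cc1cc(OC)c(OCc2ccccc2)c(OC)c1)C(=O)OC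
A5 | alternative 2 | 2-vinyloxirane (racemic) | C=CC1CO1
A6 | alternative 2 | dimethyl 2,4-trans-2-[4-(benzyloxy)-3,5-dimethoxyphenyl]-4-vinyltetrahydrofuran-3,3-dicarboxylate | COC(=O)C1(C(=O)OC)[C@@H](C=C)CO[C@@H]1c1cc(OC)c(OCc2ccccc2)c(OC)c1
A7 | alternative 3 | (S)-2-{(R)-[4-(TBSO)-3,5-dimethoxyphenyl]{[(E)-3-[4-(TBSO)-3-methoxyphenyl]prop-2-en-1-yl]oxy}methyl}oxirane (erythro; the oxirane carbon is lost as a stereocentre in the key step) | COc1cc(/C=C/CO[C@H](c2cc(OC)c(O[Si](C)(C)C(C)(C)C)c(OC)c2)[C@@H]2CO2)ccc1O[Si](C)(C)C(C)(C)C
A8 | alternative 3 | {(2S,3R,4R)-2-[4-(TBSO)-3,5-dimethoxyphenyl]-4-[4-(TBSO)-3-methoxybenzyl]tetrahydrofuran-3-yl}methanol (identical with 17) | OC[C@H]1[C@@H](Cc2ccc(O[Si](C)(C)C(C)(C)C)c(OC)c2)CO[C@@H]1c1cc(OC)c(O[Si](C)(C)C(C)(C)C)c(OC)c1
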